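**Plan**

- Labels: lactone ring O–C1(=O)–C2–C3–C4, with the ring-A benzyl on C2 and the ring-B benzyl on C3; side chain on ring B is C7 (CH bearing CH2OH) and C8 (CH(OH) bearing ring C).
- Enabling feature: in the γ-butyrolactone ring, C1 has only the ring oxygen and C2 as neighbours. Taking C1 out as CO (cuts C1–C2 and C1–O) leaves an (E)-allylic alcohol whose C2=C3 double bond already carries both arylmethyl groups and whose C4 is the CH2OH.
- Further cuts: C3–CH2(ring B) (Negishi coupling of a (Z)-2-iodoallylic alcohol with a benzylic zinc reagent), alkyne–CH2(ring A), and C7–C8 (aldol of a ring-B arylacetyl imide with O-benzylvanillin).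
- Forward: ring-A iodide (steps 1–4); ring-B arylacetic acid, anti-aldol, diol acetonide, benzylic chloride (steps 5–13); union (step 14); the lactone, the only ring built in the route, closes in step 15; acetonide hydrolysis and hydrogenolysis finish (steps 16–17).
- Stereochemistry: C7/C8 come from the (R)-4-benzyloxazolidinone in a magnesium-catalysed anti-aldol (step 9). C2/C3 are set in step 15: absolute sense from the chiral bisphosphine on palladium, trans relation from syn addition to the (E)-alkene.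

Key step: step 15

Assumption: the sense of induction of the bisphosphine in step 15 cannot be predicted from the closest known cases; the enantiomer of BICP that delivers lactone 28 is fixed in a test run on 26, and the route is written for it.

Shorthand used in the step lines: Diox = (4R,5R)-4-[4-(benzyloxy)-3-methoxyphenyl]-2,2-dimethyl-1,3-dioxan-5-yl.

**Route**

Step 1
Reactants: 1 4-(benzyloxy)-3-methoxybenzaldehyde (O-benzylvanillin)
Product: 2 [4-(benzyloxy)-3-methoxyphenyl]methanol
Conditions: NaBH4, MeOH, 0 °C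
Reagents that add atoms: none
Why: Borohydride reduction of an aromatic aldehyde to the benzylic alcohol, with the benzyl ether inert.

Step 2
Reactants: 2 [4-(benzyloxy)-3-methoxyphenyl]methanol
Product: 3 1-(benzyloxy)-4-(bromomethyl)-2-methoxybenzene
Conditions: PBr3, Et2O, 0 °C
Reagents that add atoms: phosphorus tribromide, BrP(Br)Br
Why: Bromination of a benzylic alcohol with PBr3 (substitution on the phosphite ester); the labile electron-rich bromide is made cold and used at once.

Step 3
Reactants: 3 1-(benzyloxy)-4-(bromomethyl)-2-methoxybenzene; 4 prop-2-yn-1-ol (propargyl alcohol)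
Product: 6 4-[4-(benzyloxy)-3-methoxyphenyl]but-2-yn-1-ol, via bromomagnesium acetylide 5 (not isolated)
Conditions: 4, EtMgBr (2.1 equiv), THF, 0 to 40 °C; CuCl (10 mol%); then 3, 50 °C
Reagents that add atoms: none
Why: Copper-catalysed coupling of an alkynyl Grignard reagent with a benzylic bromide; the C,O-dimagnesium salt reacts at the acetylide carbon, so the hydroxyl needs no protection.

Step 4
Reactants: 6 4-[4-(benzyloxy)-3-methoxyphenyl]but-2-yn-1-ol
Product: 8 (Z)-4-[4-(benzyloxy)-3-methoxyphenyl]-2-iodobut-2-en-1-ol, via alkenylstannane 7 (not isolated)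
Conditions: [Cp*RuCl]4 (1.5 mol%), Bu3SnH (1.05 equiv), CH2Cl2, rt; then I2 (1.1 equiv), 0 °C
Reagents that add atoms: iodine, II
Why: Ruthenium-catalysed trans-hydrostannation of a propargylic alcohol, in which the hydroxyl steers tin to the proximal alkyne carbon and hydrogen arrives anti, followed by iododestannylation with retention, should give the iodide with iodine cis to the CH2Ar group.

Step 5
Reactants: 9 5-bromo-2-hydroxy-3-methoxybenzaldehyde
Product: 10 2-(benzyloxy)-5-bromo-3-methoxybenzaldehyde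
Conditions: BnBr, K2CO3, DMF, 60 °C
Reagents that add atoms: benzyl bromide, BrCc1ccccc1
Why: Williamson etherification of the phenol; carbonate does not touch the aldehyde or the aryl bromide.

Step 6
Reactants: 10 2-(benzyloxy)-5-bromo-3-methoxybenzaldehyde
Product: 11 racemic 1-[2-(benzyloxy)-5-bromo-3-methoxyphenyl]-2,2,2-trichloroethanol
Conditions: CHCl3, DBU (1 equiv), rt
Reagents that add atoms: chloroform, ClC(Cl)Cl
Why: Base-mediated addition of the trichloromethyl anion to a non-enolisable aldehyde; the new carbinol centre is racemic and is removed in step 7.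

Step 7
Reactants: 11 racemic 1-[2-(benzyloxy)-5-bromo-3-methoxyphenyl]-2,2,2-trichloroethanol
Product: 12 [2-(benzyloxy)-5-bromo-3-methoxyphenyl]acetic acid
Conditions: NaBH4, NaOH, t-BuOH, 55 °C; then 1 M HCl
Reagents that add atoms: sodium hydroxide, [Na+].[OH-]
Why: Jocic–Reeve-type homologation: the alkoxide closes to a gem-dichloroepoxide, borohydride opens it at the benzylic carbon and the acyl chloride formed is hydrolysed, so the former aldehyde carbon becomes the CH2 of the arylacetic acid.

Step 8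
Reactants: 12 [2-(benzyloxy)-5-bromo-3-methoxyphenyl]acetic acid; 13 (R)-4-benzyl-1,3-oxazolidin-2-one
Product: 15 (R)-4-benzyl-3-{[2-(benzyloxy)-5-bromo-3-methoxyphenyl]acetyl}-1,3-oxazolidin-2-one, via mixed pivalic anhydride 14 (not isolated)
Conditions: PivCl, Et3N, THF, −20 °C; then 13, LiCl, −20 °C to rt
Reagents that add atoms: none
Why: N-Acylation of the oxazolidinone through the mixed pivalic anhydride under LiCl/Et3N, the protocol that avoids ketene formation from arylacetyl derivatives.

Step 9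
Reactants: 15 (R)-4-benzyl-3-{[2-(benzyloxy)-5-bromo-3-methoxyphenyl]acetyl}-1,3-oxazolidin-2-one; 1 4-(benzyloxy)-3-methoxybenzaldehyde
Product: 17 (R)-4-benzyl-3-{(2S,3R)-2-[2-(benzyloxy)-5-bromo-3-methoxyphenyl]-3-[4-(benzyloxy)-3-methoxyphenyl]-3-hydroxypropanoyl}-1,3-oxazolidin-2-one, via O-trimethylsilyl aldol 16 (not isolated)
Conditions: 1 (1.2 equiv), MgCl2 (20 mol%), Et3N, TMSCl, EtOAc, rt; then 1 M HCl, THF, rt
Reagents that add atoms: none
Why: Evans magnesium halide-catalysed direct anti-aldol of an N-acyloxazolidinone with a non-enolisable aromatic aldehyde: the chelated magnesium (Z)-enolate is attacked on the face away from the auxiliary benzyl group through a boat-like transition state, which should set C7 and C8 anti (2S,3R in the imide), and silylation of the aldolate turns the catalyst over.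

Step 10
Reactants: 17 (2S,3R)-anti-aldol imide
Product: 18 (1R,2R)-2-[2-(benzyloxy)-5-bromo-3-methoxyphenyl]-1-[4-(benzyloxy)-3-methoxyphenyl]propane-1,3-diol
Conditions: LiBH4, THF–MeOH, 0 °C
Reagents that add atoms: none
Why: Reductive cleavage of the imide with LiBH4 gives the primary alcohol and returns the auxiliary without touching C7, C8 or the aryl bromide.

Step 11
Reactants: 18 (1R,2R)-diol
Product: 19 (4R,5R)-5-[2-(benzyloxy)-5-bromo-3-methoxyphenyl]-4-[4-(benzyloxy)-3-methoxyphenyl]-2,2-dimethyl-1,3-dioxane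
Conditions: Me2C(OMe)2, PPTS (cat.), CH2Cl2, rt
Reagents that add atoms: 2,2-dimethoxypropane, COC(C)(C)OC
Why: Acid-catalysed transacetalisation of the 1,3-diol to the 1,3-dioxane with both aryl groups equatorial, which masks both hydroxyls against the organolithium, zinc and palladium steps.

Step 12
Reactants: 19 acetonide aryl bromide
Product: 22 [4-(benzyloxy)-3-methoxy-5-Diox-phenyl]methanol, via aryllithium 20 (not isolated), via aldehyde 21 (not isolated)
Conditions: n-BuLi, THF, −78 °C; DMF, −78 to 0 °C; then MeOH, NaBH4, 0 °C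
Reagents that add atoms: N,N-dimethylformamide, CN(C)C=O
Why: Bromine–lithium exchange outruns deprotonation at −78 °C, the aryllithium is formylated with DMF (Bouveault-type formylation) and the aldehyde is reduced by borohydride in the same flask.

Step 13
Reactants: 22 [4-(benzyloxy)-3-methoxy-5-Diox-phenyl]methanol
Product: 24 (4R,5R)-5-[2-(benzyloxy)-5-(chloromethyl)-3-methoxyphenyl]-4-[4-(benzyloxy)-3-methoxyphenyl]-2,2-dimethyl-1,3-dioxane, via benzylic mesylate 23 (not isolated)
Conditions: MsCl, Et3N, LiCl, THF, 0 °C to rt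
Reagents that add atoms: lithium chloride, [Li+].[Cl-]
Why: Mesylation of the electron-rich benzylic alcohol and chloride displacement in situ under basic conditions give the chloride without exposing the acetonide to acid.

Step 14
Reactants: 24 ring-B benzylic chloride; 8 (Z)-4-[4-(benzyloxy)-3-methoxyphenyl]-2-iodobut-2-en-1-ol
Product: 26 (E)-4-[4-(benzyloxy)-3-methoxyphenyl]-2-{[4-(benzyloxy)-3-methoxy-5-Diox-phenyl]methyl}but-2-en-1-ol, via benzylic zinc chloride 25 (not isolated)
Conditions: 24, Zn dust, LiCl, THF, 25 °C; then 8 (1.2 equiv), Pd(OAc)2 (2 mol%), SPhos (4 mol%), THF, 25 °C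
Reagents that add atoms: none
Why: LiCl-promoted zinc insertion into the benzylic chloride and Negishi coupling with the alkenyl iodide proceed with retention of alkene geometry, so the ring-B benzyl takes the place of iodine cis to the ring-A CH2 and the (E)-allylic alcohol should result; benzylic zinc reagents are known to couple in the presence of free hydroxyl groups.

Step 15
Reactants: 26 (E)-allylic alcohol; 27 carbon monoxide
Product: 28 (3R,4R)-3-[4-(benzyloxy)-3-methoxybenzyl]-4-{[4-(benzyloxy)-3-methoxy-5-Diox-phenyl]methyl}oxolan-2-one (trans lactone)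
Conditions: Pd2(dba)3·CHCl3 (4 mol%), BICP (10 mol%, the enantiomer that delivers 28), CO (40 bar), H2 (10 bar), CH2Cl2, 80 °C
Reagents that add atoms: none
Why: Proposed new method: a palladium hydride formed from Pd(0), the bisphosphine and H2 adds syn across C2=C3 with H to the fully substituted C3 and Pd to the less hindered C2, CO inserts with retention at C2, and the C4 hydroxyl attacks the acyl-palladium to form C1–O and return the hydride; the closest known reaction type is the palladium-catalysed cyclocarbonylation of secondary and tertiary allylic alcohols to γ-butyrolactones under CO/H2, including asymmetric versions with chiral 1,4-bisphosphines, here extended to a primary allylic alcohol with a trisubstituted alkene. The lactone ring closes by 5-exo-trig acyl substitution of the C4 oxygen on the acyl-palladium carbon C1. C3 and C2 are set together in the hydropalladation: the alkene face is chosen by the chiral bisphosphine (catalyst control, the side-chain centres being too remote to matter), and the trans relation follows from syn addition of H and Pd to the (E)-alkene, whose two arylmethyl groups are cis, with retention in the CO insertion. The step needs Pd–C2 regioselectivity, CO insertion faster than β-hydride elimination towards either benzylic CH2, and no ionisation of the primary allylic C–O bond; these are addressed by the trisubstituted alkene (palladium avoids the tertiary carbon and only Pd at C2 leads to a five-membered ring), by high CO pressure with a chelating ligand that leaves no free cis site, and by acid-free conditions in which hydroxyl is a poor leaving group.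

Step 16
Reactants: 28 tri-O-benzyl acetonide lactone
Product: 29 (3R,4R)-3-[4-(benzyloxy)-3-methoxybenzyl]-4-({4-(benzyloxy)-3-[(1R,2R)-1-(4-(benzyloxy)-3-methoxyphenyl)-1,3-dihydroxypropan-2-yl]-5-methoxyphenyl}methyl)oxolan-2-one
Conditions: AcOH–H2O (4:1), 40 °C
Reagents that add atoms: none
Why: Mild aqueous acid hydrolysis of the isopropylidene acetal, done while the phenols are still benzylated so that the C8 benzylic position is less prone to ionise; the lactone and its trans C2/C3 centres are stable to acid.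

Step 17
Reactants: 29 tri-O-benzyl diol lactone
Product: 30 CNP0109231.2, (3R,4R)-4-({4-hydroxy-3-[(1R,2R)-1,3-dihydroxy-1-(4-hydroxy-3-methoxyphenyl)propan-2-yl]-5-methoxyphenyl}methyl)-3-(4-hydroxy-3-methoxybenzyl)oxolan-2-one
Conditions: H2 (1 atm), 10% Pd/C, EtOAc–EtOH, rt
Reagents that add atoms: none
Why: Hydrogenolysis of the three aryl benzyl ethers over Pd/C under neutral conditions at 1 atm, where phenolic benzyl ethers should cleave much faster than the secondary benzylic C8–OH.

**Compound list**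

1 | 4-(benzyloxy)-3-methoxybenzaldehyde | COc1cc(C=O)ccc1OCc1ccccc1 | starting material
2 | [4-(benzyloxy)-3-methoxyphenyl]methanol | COc1cc(CO)ccc1OCc1ccccc1 | intermediate
3 | 1-(benzyloxy)-4-(bromomethyl)-2-methoxybenzene | COc1cc(CBr)ccc1OCc1ccccc1 | intermediate
4 | prop-2-yn-1-ol | C#CCO | starting material
5 | bis(bromomagnesium) derivative of prop-2-yn-1-ol (C-acetylide, O-alkoxide; not isolated) | Br[Mg]C#CCO[Mg]Br | intermediate
6 | 4-[4-(benzyloxy)-3-methoxyphenyl]but-2-yn-1-ol | OCC#CCc1ccc(OCc2ccccc2)c(OC)c1 | intermediate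
7 | (Z)-4-[4-(benzyloxy)-3-methoxyphenyl]-2-(tributylstannyl)but-2-en-1-ol (not isolated) | OC/C([Sn](CCCC)(CCCC)CCCC)=C/Cc1ccc(OCc2ccccc2)c(OC)c1 | intermediate
8 | (Z)-4-[4-(benzyloxy)-3-methoxyphenyl]-2-iodobut-2-en-1-ol | OC/C(I)=C/Cc1ccc(OCc2ccccc2)c(OC)c1 | intermediate
9 | 5-bromo-2-hydroxy-3-methoxybenzaldehyde | COc1cc(Br)cc(C=O)c1O | starting material
10 | 2-(benzyloxy)-5-bromo-3-methoxybenzaldehyde | COc1cc(Br)cc(C=O)c1OCc1ccccc1 | intermediate
11 | racemic 1-[2-(benzyloxy)-5-bromo-3-methoxyphenyl]-2,2,2-trichloroethanol | COc1cc(Br)cc(C(O)C(Cl)(Cl)Cl)c1OCc1ccccc1 | intermediate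
12 | [2-(benzyloxy)-5-bromo-3-methoxyphenyl]acetic acid | COc1cc(Br)cc(CC(=O)O)c1OCc1ccccc1 | intermediate
13 | (R)-4-benzyl-1,3-oxazolidin-2-one | O=C1N[C@H](Cc2ccccc2)CO1 | starting material
14 | [2-(benzyloxy)-5-bromo-3-methoxyphenyl]acetic pivalic anhydride (not isolated) | COc1cc(Br)cc(CC(=O)OC(=O)C(C)(C)C)c1OCc1ccccc1 | intermediate
15 | (R)-4-benzyl-3-{[2-(benzyloxy)-5-bromo-3-methoxyphenyl]acetyl}-1,3-oxazolidin-2-one | COc1cc(Br)cc(CC(=O)N2[C@H](Cc3ccccc3)COC2=O)c1OCc1ccccc1 | intermediate
16 | (R)-4-benzyl-3-{(2S,3R)-2-[2-(benzyloxy)-5-bromo-3-methoxyphenyl]-3-[4-(benzyloxy)-3-methoxyphenyl]-3-[(trimethylsilyl)oxy]propanoyl}-1,3-oxazolidin-2-one (not isolated) | COc1cc(Br)cc([C@H](C(=O)N2[C@H](Cc3ccccc3)COC2=O)[C@@H](O[Si](C)(C)C)c2ccc(OCc3ccccc3)c(OC)c2)c1OCc1ccccc1 | intermediate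
17 | (R)-4-benzyl-3-{(2S,3R)-2-[2-(benzyloxy)-5-bromo-3-methoxyphenyl]-3-[4-(benzyloxy)-3-methoxyphenyl]-3-hydroxypropanoyl}-1,3-oxazolidin-2-one | COc1cc(Br)cc([C@H](C(=O)N2[C@H](Cc3ccccc3)COC2=O)[C@@H](O)c2ccc(OCc3ccccc3)c(OC)c2)c1OCc1ccccc1 | intermediate
18 | (1R,2R)-2-[2-(benzyloxy)-5-bromo-3-methoxyphenyl]-1-[4-(benzyloxy)-3-methoxyphenyl]propane-1,3-diol | COc1cc(Br)cc([C@H](CO)[C@@H](O)c2ccc(OCc3ccccc3)c(OC)c2)c1OCc1ccccc1 | intermediate
19 | (4R,5R)-5-[2-(benzyloxy)-5-bromo-3-methoxyphenyl]-4-[4-(benzyloxy)-3-methoxyphenyl]-2,2-dimethyl-1,3-dioxane | COc1cc(Br)cc([C@H](CO2)[C@@H](OC2(C)C)c2ccc(OCc3ccccc3)c(OC)c2)c1OCc1ccccc1 | intermediate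
20 | {4-(benzyloxy)-3-methoxy-5-[(4R,5R)-4-(4-(benzyloxy)-3-methoxyphenyl)-2,2-dimethyl-1,3-dioxan-5-yl]phenyl}lithium (not isolated) | COc1cc([Li])cc([C@H](CO2)[C@@H](OC2(C)C)c2ccc(OCc3ccccc3)c(OC)c2)c1OCc1ccccc1 | intermediate
21 | 4-(benzyloxy)-3-methoxy-5-[(4R,5R)-4-(4-(benzyloxy)-3-methoxyphenyl)-2,2-dimethyl-1,3-dioxan-5-yl]benzaldehyde (not isolated) | COc1cc(C=O)cc([C@H](CO2)[C@@H](OC2(C)C)c2ccc(OCc3ccccc3)c(OC)c2)c1OCc1ccccc1 | intermediate
22 | {4-(benzyloxy)-3-methoxy-5-[(4R,5R)-4-(4-(benzyloxy)-3-methoxyphenyl)-2,2-dimethyl-1,3-dioxan-5-yl]phenyl}methanol | COc1cc(CO)cc([C@H](CO2)[C@@H](OC2(C)C)c2ccc(OCc3ccccc3)c(OC)c2)c1OCc1ccccc1 | intermediate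
23 | {4-(benzyloxy)-3-methoxy-5-[(4R,5R)-4-(4-(benzyloxy)-3-methoxyphenyl)-2,2-dimethyl-1,3-dioxan-5-yl]phenyl}methyl methanesulfonate (not isolated) | COc1cc(COS(C)(=O)=O)cc([C@H](CO2)[C@@H](OC2(C)C)c2ccc(OCc3ccccc3)c(OC)c2)c1OCc1ccccc1 | intermediate
24 | (4R,5R)-5-[2-(benzyloxy)-5-(chloromethyl)-3-methoxyphenyl]-4-[4-(benzyloxy)-3-methoxyphenyl]-2,2-dimethyl-1,3-dioxane | COc1cc(CCl)cc([C@H](CO2)[C@@H](OC2(C)C)c2ccc(OCc3ccccc3)c(OC)c2)c1OCc1ccccc1 | intermediate
25 | ({4-(benzyloxy)-3-methoxy-5-[(4R,5R)-4-(4-(benzyloxy)-3-methoxyphenyl)-2,2-dimethyl-1,3-dioxan-5-yl]phenyl}methyl)zinc chloride (not isolated) | COc1cc(C[Zn]Cl)cc([C@H](CO2)[C@@H](OC2(C)C)c2ccc(OCc3ccccc3)c(OC)c2)c1OCc1ccccc1 | intermediate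
26 | (E)-4-[4-(benzyloxy)-3-methoxyphenyl]-2-({4-(benzyloxy)-3-methoxy-5-[(4R,5R)-4-(4-(benzyloxy)-3-methoxyphenyl)-2,2-dimethyl-1,3-dioxan-5-yl]phenyl}methyl)but-2-en-1-ol | OC/C(Cc1cc(OC)c(OCc2ccccc2)c([C@H](CO3)[C@@H](OC3(C)C)c3ccc(OCc4ccccc4)c(OC)c3)c1)=C/Cc1ccc(OCc2ccccc2)c(OC)c1 | intermediate
27 | carbon monoxide | [C-]#[O+] | starting material
28 | (3R,4R)-3-[4-(benzyloxy)-3-methoxybenzyl]-4-({4-(benzyloxy)-3-methoxy-5-[(4R,5R)-4-(4-(benzyloxy)-3-methoxyphenyl)-2,2-dimethyl-1,3-dioxan-5-yl]phenyl}methyl)oxolan-2-one | COc1cc(C[C@H]2C(=O)OC[C@@H]2Cc2cc(OC)c(OCc3ccccc3)c([C@H](CO4)[C@@H](OC4(C)C)c4ccc(OCc5ccccc5)c(OC)c4)c2)ccc1OCc1ccccc1 | intermediate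
29 | (3R,4R)-3-[4-(benzyloxy)-3-methoxybenzyl]-4-({4-(benzyloxy)-3-[(1R,2R)-1-(4-(benzyloxy)-3-methoxyphenyl)-1,3-dihydroxypropan-2-yl]-5-methoxyphenyl}methyl)oxolan-2-one | COc1cc(C[C@H]2C(=O)OC[C@@H]2Cc2cc(OC)c(OCc3ccccc3)c([C@H](CO)[C@@H](O)c3ccc(OCc4ccccc4)c(OC)c3)c2)ccc1OCc1ccccc1 | intermediate
30 | CNP0109231.2, (3R,4R)-4-({4-hydroxy-3-[(1R,2R)-1,3-dihydroxy-1-(4-hydroxy-3-methoxyphenyl)propan-2-yl]-5-methoxyphenyl}methyl)-3-(4-hydroxy-3-methoxybenzyl)oxolan-2-one | COc1cc(C[C@H]2C(=O)OC[C@@H]2Cc2cc(OC)c(O)c([C@H](CO)[C@@H](O)c3ccc(O)c(OC)c3)c2)ccc1O | target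

**Count**

Total steps: 17. Longest linear sequence: 13 steps (steps 5–17, from 9).

**Steps most likely to fail**

Step 15. The primary allylic alcohol may ionise to a π-allyl complex. The C2-alkylpalladium may undergo β-hydride elimination into conjugation with either aryl ring before CO inserts. The alkene face may be poorly discriminated. The fallback uses known chemistry and sets out from aldehyde 21 (step 12 stopped before the borohydride) and bromide 3. Stobbe condensation of 21 with dimethyl succinate (KOt-Bu, t-BuOH) should give the (E)-arylidenesuccinic acid 1-methyl ester F1. Rhodium-catalysed asymmetric hydrogenation with a chiral bisphosphine of the DIOP type, in the enantiomer that gives the R acid, should give the (R)-2-(arylmethyl)succinic acid 1-methyl ester F2. Reduction of the ester group of its potassium salt with Ca(BH4)2 and mild acidification should close the (R)-4-(arylmethyl)oxolan-2-one F3. Its lithium enolate (LiHMDS, THF, −78 °C) is alkylated by 3 anti to the C3 substituent, which returns the route at the trans lactone 28.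

Step 9. The more acidic arylacetyl imide may erode the anti and facial selectivity, through a background silyl ketene aminal pathway or epimerisation at C7 after silylation, and addition to the electron-rich aldehyde may be slow. The fallback sets out from aldehyde 10. Vinylmagnesium bromide should give the racemic 1-[2-(benzyloxy)-5-bromo-3-methoxyphenyl]prop-2-en-1-ol F4. Palladium-catalysed borylation with B2pin2 under base-free conditions, where allylic C–O activation should outrun insertion into the aryl bromide, gives with allylic transposition the (E)-3-arylallyl pinacol boronate F5. Allylboration of 1 catalysed by the chiral phosphoric acid (R)-TRIP (toluene, −30 °C) passes through a chair transition state in which the (E)-boronate can only give the anti product, attack being expected on the Re face; this should give the (1R,2S)-2-[2-(benzyloxy)-5-bromo-3-methoxyphenyl]-1-[4-(benzyloxy)-3-methoxyphenyl]but-3-en-1-ol F6. Ozonolysis at −78 °C with NaBH4 work-up returns the route at diol 18.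

Step 14. The benzylic zinc reagent may be protonated by the free hydroxyl of 8, and Wurtz-type homocoupling may occur during zinc insertion into the electron-rich benzylic chloride. The fallback reverses the polarity and needs no organozinc. It sets out from stannane 7 (step 4 stopped before the iodine) and chloride 24, which are joined in a copper-assisted Stille coupling (Pd2(dba)3, tri(2-furyl)phosphine, CuI, NMP, 50 °C) with retention of geometry, returning the route at 26. No new compound is made.

**Further compounds**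

F1 | step 15 | (E)-3-(methoxycarbonyl)-4-{4-(benzyloxy)-3-methoxy-5-[(4R,5R)-4-(4-(benzyloxy)-3-methoxyphenyl)-2,2-dimethyl-1,3-dioxan-5-yl]phenyl}but-3-enoic acid | COC(=O)/C(CC(=O)O)=C/c1cc(OC)c(OCc2ccccc2)c([C@H](CO3)[C@@H](OC3(C)C)c3ccc(OCc4ccccc4)c(OC)c3)c1
F2 | step 15 | (3R)-3-(methoxycarbonyl)-4-{4-(benzyloxy)-3-methoxy-5-[(4R,5R)-4-(4-(benzyloxy)-3-methoxyphenyl)-2,2-dimethyl-1,3-dioxan-5-yl]phenyl}butanoic acid | COC(=O)[C@@H](CC(=O)O)Cc1cc(OC)c(OCc2ccccc2)c([C@H](CO3)[C@@H](OC3(C)C)c3ccc(OCc4ccccc4)c(OC)c3)c1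
F3 | step 15 | (4R)-4-({4-(benzyloxy)-3-methoxy-5-[(4R,5R)-4-(4-(benzyloxy)-3-methoxyphenyl)-2,2-dimethyl-1,3-dioxan-5-yl]phenyl}methyl)oxolan-2-one | O=C1OC[C@@H](C1)Cc1cc(OC)c(OCc2ccccc2)c([C@H](CO3)[C@@H](OC3(C)C)c3ccc(OCc4ccccc4)c(OC)c3)c1
F4 | step 9 | racemic 1-[2-(benzyloxy)-5-bromo-3-methoxyphenyl]prop-2-en-1-ol | C=CC(O)c1cc(Br)cc(OC)c1OCc1ccccc1
F5 | step 9 | 2-{(E)-3-[2-(benzyloxy)-5-bromo-3-methoxyphenyl]prop-2-en-1-yl}-4,4,5,5-tetramethyl-1,3,2-dioxaborolane | CC1(C)OB(C/C=C/c2cc(Br)cc(OC)c2OCc2ccccc2)OC1(C)C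
F6 | step 9 | (1R,2S)-2-[2-(benzyloxy)-5-bromo-3-methoxyphenyl]-1-[4-(benzyloxy)-3-methoxyphenyl]but-3-en-1-ol | COc1cc(Br)cc([C@H](C=C)[C@@H](O)c2ccc(OCc3ccccc3)c(OC)c2)c1OCc1ccccc1
F0 | step 14 | none | none
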